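Compare the two columns of the violet run, which is this flask followed so far: from 15.0 min to 25.0 min the substrate loses 20 percentage points and the target gains 1 point, yet in the first 5.00 min target took 33.0 % of the substrate lost.

- violet: substrate 0.40 M; solid reagent 1 M; the very flask that is asked about, followed so far
- flask: substrate 0.40 M; solid reagent 1.00 M; time 25 min

- violet (time / min: target / %, substrate / %): 1.50: 1.7, 94.7; 5.00: 6.5, 80.3; 8.00: 9.6, 68.8; 15.0: 12.3, 47.4; 20.0: 13.2, 35.6; 25.0: 13.3, 27.3

(standard deviation of a reading: 0.5 percentage points)

- alpha: at 25 min add substrate, 50.0 % of the amount charged, then wait 50 min
- theta: change nothing and wait 50 min more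
- gamma: at 25 min take out 90 % of the target then present, then wait 50 min

- target, in percent of the substrate first charged, at 25 min
- the option that brings most further target ("none" if no option brings more than 2 percentage points) (alpha / theta / gamma / none)
- target present, with what was taken out counted in, in percent of the substrate first charged, after alpha
- target present, with what was taken out counted in, in percent of the substrate first charged, after gamma

- solid, in amounts per volume of the solution: solid reagent
- target taken out counts as made
- at the start none of the solid reagent is in solution
- additions bring no volume worth counting

Read the flat stretch as a crossing. Target gains just 1 point while substrate goes from 47.4 % to 27.3 %, so take its making and its loss to scale alike with substrate, which then cancels. That gives a ceiling of c_target, read off the last reading at 0.0532 M, the concentration at which making and loss of target cross, a quasi-steady state. Assume the share of substrate reaching target falls in a straight line from the early value to zero at the ceiling.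

Now turn each setting by hand. Wait (theta): c_target stands at the ceiling, so expect no gain. Add substrate (alpha): the ceiling does not move, so expect 13.3 % again. Take out target (gamma): this banks 12.0 % and opens a gap. The readings halve substrate in 12.6 min, so count nearly all of the remaining 27.3 % as spent during the wait. The straight-line share then gives a gain of 5.9 points, a total of 19.2 %. This reckoning picks gamma.

The forecast differs. Holding that “target is lost as it forms”, it gives 13.3 % now, best option none, 10.5 % after alpha and 14.8 % after gamma.

The flask gives 13.7 % now, best option gamma, 12.8 % after alpha and 20.3 % after gamma.

    substrate + intermediate → side product (k = 0.0261 L mol⁻¹ s⁻¹)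
    solid reagent ⇌ partner, rate k2*(cs2 - [partner]) while solid is left; crystals form when [partner] > cs2 (solubility = 0.160 M, k = 0.123 s⁻¹)
    intermediate ⇌ target (K = 3.60, k = 0.0256 s⁻¹)
    intermediate ⇌ isomer of the product (K = 180, k = 8.61 × 10⁻⁴ s⁻¹)
    substrate + partner → intermediate + by-product (k = 0.00346 L mol⁻¹ s⁻¹)

Target and intermediate relax into each other with a half-life of 0.353 min, far shorter than 25 min. Gamma gains 6.6 points against the reckoned 5.9 points. Alpha and theta change target by −0.9 points and −3.2 points: neither gains, as the ceiling said, but both lose, which the ceiling did not say.

Take the neighbour flask with 1.6 M of substrate: the ceiling gives 3.32 % of its charge. The computed target in that neighbour flask at 25 min is 4.37 % of its charge, which is 0.0699 M.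

The readings are calculated on assumed constants.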